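If a species is lost at a rate proportional to its own amount and nothing feeds it any longer, the rate integrates in closed form: the later amount is the earlier amount times exp(−k × elapsed time). This is first-order decay, and you can use it on the target in a flask where starting material is fed over 2.0 min into partner, second substrate and protic impurity.

| flask | starting material | partner | second substrate | protic impurity | remark | time |
|---|---|---|---|---|---|---|
| dusk | 0.013 M (fed, over 2.0 min) | 0.0234 M | 0.013 M | 9.1 mM | run made earlier; the fed solution adds 0.50 times the starting volume |  |
| midnight | 0.013 M (fed, over 2.0 min) | 0.0234 M | 0.013 M | 14 mM | run made earlier; the fed solution adds 0.50 times the starting volume |  |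
| winter | 0.013 M (fed, over 2.0 min) | 0.0234 M | 0.0065 M | 6.5 mM | run made earlier; the fed solution adds 0.50 times the starting volume |  |
| flask | 0.013 M (fed, over 2.0 min) | 0.0234 M | 0.0130 M | 6.50 mM | the fed solution adds 0.50 times the starting volume | 15 h |

| run | time / h | target / % | starting material / % |
|---|---|---|---|
| dusk | 0.333 | 33 | 53 |
| dusk | 0.667 | 42 | 38 |
| dusk | 1.33 | 44 | 27 |
| dusk | 2.50 | 40 | 17 |
| dusk | 5.00 | 28 | 11 |
| dusk | 10.0 | 15 | 8 |
| dusk | 20.0 | 5 | 2 |
| midnight | 0.333 | 29 | 57 |
| midnight | 0.667 | 33 | 45 |
| midnight | 1.33 | 33 | 37 |
| midnight | 2.50 | 27 | 23 |
| midnight | 5.00 | 19 | 17 |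
| midnight | 10.0 | 12 | 6 |
| midnight | 20.0 | 3 | 4 |
| winter | 0.333 | 45 | 53 |
| winter | 0.833 | 59 | 27 |
| winter | 2.50 | 59 | 12 |
| winter | 6.00 | 40 | 4 |
| winter | 20.0 | 9 | 0 |

(standard deviation of a reading: 1.5 percentage points)

- every charge counts on the volume at the start, and the solution that is fed holds the whole dose

- when, up to 15 h, the flask holds most target
- the amount of target, in percent of the starting material charged, at that time
- the first time at which target reaches 35%, in the same percent

Target rises and then falls in the winter run, so you want to read its loss late. In the winter run at 6.00 h, starting material reads 4% against 40% of target, so treat the later fall as loss. Target then reaches 9% at 20.0 h, which gives a late loss constant of target, the k of the formula, of 0.107 /h as a reading. You can test it on dusk, which has different charges: from 28% at 5.00 h it gives 5.62% at 20.0 h, and the reading is 5%.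

The flask has winter's impurity and dusk's second substrate. My own estimate therefore puts its peak between dusk's 44% and winter's 59%, near 1.33 h, with 35% passed just before 0.333 h. From 1.33 h to 15 h the formula keeps a fraction 0.233, so I expect 10.3% to 13.7% of target at the end.

The forecast gave 52% at 1.5 h and 35% at 0.3 h, with “a flat maximum near 52% at about 1.5 h”.

The flask gives 49.5% at 1.27 h, reaches 35% at 0.289 h, and holds 9.92% of target at 15 h.

    starting material + partner → target (k = 3.50 /M/min)
    second substrate + partner → second product (k = 2.90 /M/min)
    starting material + second substrate → cross product (k = 1.50 /M/min)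
    target ⇌ isomer of the product (K = 16.0, k = 0.00260 /min)
    partner + protic impurity → quenched reagent (k = 16.0 /M/min)

At 0.247 h, starting material has a half-life of 0.55 h by the step into target. Target's forward half-life into its isomer, 4.4 h, is longer than that. The same half-life is shorter than the 15 h allowed. Starting from the flask's peak, 0.107 /h keeps a fraction 0.232, which gives 11.5% against the 9.92% found.

In the neighbour with 0.0026 M of protic impurity, the best is 57.2%. Assuming the same span as in the flask, the fraction gives 13.3% at 15 h, and the computed neighbour holds 12.0%.

Readings and results were generated by integration for an exercise; scatter was added.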